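**Plan**

- Numbering (hydroazulene): C3 = carbinol carbon with isopropyl, C3a = ring-fusion CH, C4 = ester carbinol, C5 = CH2, C6 = C(=CH2), C7 = CH–OH, C8 = CH2, C8a = quaternary carbon with CH3.
- Retrosynthesis: cut the aryl ester C–O; the C7–OH bond (late allylic C–H oxidation); the C8a–CH3 and C3a–H bonds (reductive methylation of a C3a=C8a alkene); then C4–C5 and C7–C8 together, a (4+3) annulation.
- What allows it: C5–C6(=CH2)–C7 is a 2-methylenepropane-1,3-diyl unit, and its partners C4 and C8 are exocyclic to the neighbouring cyclopentane atoms C3a and C8a. C4=C3a–C8a=C8 can therefore be the silyl dienol ether of a 2-methylcyclopent-1-ene-1-carbaldehyde, and the three-carbon unit a 2-(silylmethyl)allyl cation.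
- Forward: (S)-terpinen-4-ol is ring-contracted (ozonolysis, aldol) to that cyclopentene aldehyde (terpene C4, C7 and C2 become C3, C8 and C4). The seven-membered ring is then annulated in one step, followed by methyl/hydrogen delivery to C8a/C3a, reduction at C4, esterification and oxidation at C7.
- Stereochemistry: C3 comes from the terpene; the C8a methyl is delivered through a silicon tether from the C3 oxygen and C3a–H by hydrogen-atom transfer to the opposite face; C4 is set by dissolving-metal reduction to the more stable carbinol; C7 by SeO2 oxidation on the face away from the C8a methyl.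

Key step: step 5

Remark: (S)-(+)-terpinen-4-ol is taken to be available in high enantiomeric purity; the enol ether geometry of 5 and the C4 configuration in 7, 8 and 9 have no bearing on the route.

**Route**

Step 1
Reactants: 1 (S)-(+)-terpinen-4-ol
Product: 2 triethyl{[(1S)-4-methyl-1-(propan-2-yl)cyclohex-3-en-1-yl]oxy}silane
Conditions: Et3SiOTf, 2,6-lutidine, CH2Cl2, 0 °C
Reagents that add atoms: triethylsilyl trifluoromethanesulfonate, CC[Si](CC)(CC)OS(=O)(=O)C(F)(F)F
Why: Silyl ether formation with a silyl triflate, the usual way to cap a tertiary alcohol; the group prevents retro-aldol cleavage and dehydration of the β-oxygenated aldehyde of steps 2 and 3 and leaves the stereocenter untouched.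

Step 2
Reactants: 2 silyl ether
Product: 3 (3S)-6-oxo-3-(propan-2-yl)-3-[(triethylsilyl)oxy]heptanal
Conditions: O3, CH2Cl2–MeOH, −78 °C; then Me2S, −78 → 23 °C
Reagents that add atoms: ozone, [O-][O+]=O
Why: Ozonolysis with reductive work-up cleaves the only C=C bond to the methyl ketone and the aldehyde.

Step 3
Reactants: 3 keto aldehyde
Product: 4 (5R)-2-methyl-5-(propan-2-yl)-5-[(triethylsilyl)oxy]cyclopent-1-ene-1-carbaldehyde
Conditions: piperidine (0.3 equiv), AcOH (0.3 equiv), toluene, 80 °C
Reagents that add atoms: none
Why: Intramolecular aldol condensation through the piperidine enamine of the aldehyde, which closes the five-membered ring onto the methyl ketone and dehydrates to the tetrasubstituted enal (the known ring contraction of limonene-type keto aldehydes); the carbinol center is not involved.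

Step 4
Reactants: 4 enal
Product: 5 triethyl{[(1R,2E)-3-methylidene-1-(propan-2-yl)-2-{[(trimethylsilyl)oxy]methylidene}cyclopentyl]oxy}silane
Conditions: Me3SiOTf, Et3N, Et2O, −20 → 0 °C
Reagents that add atoms: trimethylsilyl trifluoromethanesulfonate, C[Si](C)(C)OS(=O)(=O)C(F)(F)F
Why: Soft enolisation (O-silylation, then γ-deprotonation) to the 1-siloxy diene; the amine should take a proton from the unhindered methyl group (future C8) rather than from the ring CH2, which gives the s-cis diene with both double bonds exocyclic.

Step 5
Reactants: 5 silyl dienol ether; 6 [2-(chloromethyl)prop-2-en-1-yl]trimethylsilane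
Product: 9 (3R)-6-methylidene-3-(propan-2-yl)-1,2,3,4,5,6,7,8-octahydroazulene-3,4-diol (both C4 epimers), via allylated enal 7 (not isolated), via bis-silyl ether 8 (not isolated)
Conditions: AgOTf, 2,6-di-tert-butyl-4-methylpyridine (0.3 equiv), CH2Cl2, −60 → −20 °C; then Et3N; Bu4NF, THF, 0 → 23 °C
Reagents that add atoms: none
Why: Proposed new method: AgOTf takes chloride from 6 and the 2-(trimethylsilylmethyl)allyl cation is captured at a CH2 terminus by C8, the γ-carbon of silyl dienol ether 5, which leaves an O-silyl oxocarbenium ion at C4 (silylated 7); the allylsilane terminus C5 then adds to C4 with loss of its silyl group, which creates the exocyclic methylene and Me3SiOTf, so that the first bond formation supplies the Lewis acid for the second. The closest known reaction types are the (4+3) cycloaddition of 2-(silylmethyl)allyl cations with 1,3-dienes, the silver-promoted γ-alkylation of siloxy dienes with allylic halides and the intramolecular Hosomi–Sakurai reaction; their union on a silyl dienol ether, with the aldehyde oxygen kept at C4, has not been shown. The seven-membered ring closes in the second bond formation, 7-endo-trig with respect to the allylsilane double bond, and the cis-locked C3a=C8a double bond holds the chain and the formyl carbon together as in an ortho-disubstituted arene. C4 is the only new stereocenter; it forms without control, is carried as both epimers and is erased in step 6, while C3 is not touched. The step needs γ- over α-attack on the dienol ether, secured by the fully substituted C3a next to the quaternary C3, and 1,2- over 1,4-addition of the allylsilane, secured by the higher electrophilicity of the silylated aldehyde carbon and by the strain of the alternative spiro ring with a new quaternary carbon at C8a; fluoride then removes both silyl groups.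

Step 6
Reactants: 9 diol
Product: 10 (3R)-3-hydroxy-6-methylidene-3-(propan-2-yl)-2,3,5,6,7,8-hexahydroazulen-4(1H)-one
Conditions: Dess–Martin periodinane, NaHCO3, CH2Cl2, 0 °C
Reagents that add atoms: none
Why: Dess–Martin oxidation of the secondary allylic alcohol (the tertiary one cannot react) removes the uncontrolled C4 stereocenter and gives the enone whose β-carbon is C8a.

Step 7
Reactants: 10 hydroxy enone
Product: 11 (3R)-3-{[(bromomethyl)dimethylsilyl]oxy}-6-methylidene-3-(propan-2-yl)-2,3,5,6,7,8-hexahydroazulen-4(1H)-one
Conditions: BrCH2SiMe2Cl, AgOTf, 2,6-lutidine, CH2Cl2, −40 → 0 °C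
Reagents that add atoms: (bromomethyl)chlorodimethylsilane, C[Si](C)(Cl)CBr
Why: Silylation of the hindered tertiary alcohol with the silyl triflate made in the flask and a non-nucleophilic base (so that the acidic C5 methylene is left alone) installs the Stork–Nishiyama radical tether on the C3 oxygen.

Step 8
Reactants: 11 bromomethylsilyl ether
Product: 12 trans-fused 6-methylidene-3-(propan-2-yl)octahydroazulen-4(1H)-one in which O3 and a CH2 on C8a are joined by SiMe2 (six-membered oxasilane ring on the face of the C3 oxygen; 3a-H on the opposite face)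
Conditions: Bu3SnH (slow addition), AIBN (cat.), benzene, 80 °C
Reagents that add atoms: none
Why: Tin hydride radical cyclisation (steps 7, 8 and 10 together are Stork's reductive methylation): the nucleophilic silylmethyl radical, held on the C3 oxygen, can reach C8a only on the face of that oxygen and adds there as a 6-endo conjugate addition to the enone, and the α-keto radical at C3a, now the one-atom bridge of the oxasilabicycle, takes hydrogen from Bu3SnH on the face away from the SiMe2 bridge, which gives the trans ring fusion.

Step 9
Reactants: 12 siloxane ketone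
Product: 13 the C4 alcohol of 12 (4-OH cis to 3a-H)
Conditions: Li, NH3(l)–THF, −78 °C; then NH4Cl
Reagents that add atoms: none
Why: Dissolving-metal reduction of the ketone is under thermodynamic control and should give the pseudo-equatorial carbinol, with oxygen cis to 3a-H and away from the axial C8a substituent (a hydride reagent would attack from the open face and give the epimer); the isolated 1,1-disubstituted alkene is not reduced.

Step 10
Reactants: 13 siloxane alcohol
Product: 14 (3R,3aS,4S,8aS)-8a-methyl-6-methylidene-3-(propan-2-yl)decahydroazulene-3,4-diol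
Conditions: Bu4NF, DMF, 70 °C
Reagents that add atoms: none
Why: Fluoride-induced cleavage of the Si–O bond and protodesilylation of the Si–CH2 bond turn the tether carbon into the C8a methyl group, whose configuration (cis to the C3 hydroxyl) was fixed in step 8.

Step 11
Reactants: 14 diol; 15 4-acetoxybenzoic acid
Product: 16 (3R,3aS,4S,8aS)-3-hydroxy-8a-methyl-6-methylidene-3-(propan-2-yl)decahydroazulen-4-yl 4-(acetyloxy)benzoate
Conditions: DCC, DMAP (0.3 equiv), CH2Cl2, 0 → 23 °C
Reagents that add atoms: none
Why: Steglich esterification; only the secondary C4 hydroxyl is acylated because the C3 hydroxyl is tertiary and flanked by the isopropyl group, and the configuration at C4 is retained.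

Step 12
Reactants: 16 ester
Product: 17 (3R,3aS,4S,7S,8aR)-3,7-dihydroxy-8a-methyl-6-methylidene-3-(propan-2-yl)decahydroazulen-4-yl 4-(acetyloxy)benzoate
Conditions: SeO2 (0.5 equiv), t-BuOOH, CH2Cl2, 0 → 23 °C
Reagents that add atoms: tert-butyl hydroperoxide, CC(C)(C)OO; selenium dioxide, O=[Se]=O
Why: Selenium dioxide allylic hydroxylation (ene reaction, then [2,3]-sigmatropic shift, under Sharpless–Umbreit conditions): of the two allylic methylenes, C5 is deactivated and shielded by the neighbouring aroyloxy group, so C7 should react, and the oxygen should arrive on the face away from the axial C8a methyl, cis to the C4 ester.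

Step 13
Reactants: 17 allylic alcohol
Product: 18 ferugin, (3R,3aS,4S,7S,8aR)-3,7-dihydroxy-8a-methyl-6-methylidene-3-(propan-2-yl)decahydroazulen-4-yl 4-hydroxybenzoate
Conditions: NH3, MeOH, 0 °C
Reagents that add atoms: none
Why: Chemoselective aminolysis of the phenolic acetate, which is far more electrophilic than the hindered secondary benzoate and should be cleaved at low temperature without acyl migration to the C7 hydroxyl.

**Compound list**

1 | (S)-(+)-terpinen-4-ol, (1S)-4-methyl-1-(propan-2-yl)cyclohex-3-en-1-ol | CC1=CC[C@](O)(C(C)C)CC1 | starting material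
2 | triethyl{[(1S)-4-methyl-1-(propan-2-yl)cyclohex-3-en-1-yl]oxy}silane | CC1=CC[C@](O[Si](CC)(CC)CC)(C(C)C)CC1 | intermediate
3 | (3S)-6-oxo-3-(propan-2-yl)-3-[(triethylsilyl)oxy]heptanal | CC(=O)CC[C@@](O[Si](CC)(CC)CC)(C(C)C)CC=O | intermediate
4 | (5R)-2-methyl-5-(propan-2-yl)-5-[(triethylsilyl)oxy]cyclopent-1-ene-1-carbaldehyde | CC1=C(C=O)[C@](O[Si](CC)(CC)CC)(C(C)C)CC1 | intermediate
5 | triethyl{[(1R,2E)-3-methylidene-1-(propan-2-yl)-2-{[(trimethylsilyl)oxy]methylidene}cyclopentyl]oxy}silane | C[Si](C)(C)O/C=C1\C(=C)CC[C@@]1(O[Si](CC)(CC)CC)C(C)C | intermediate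
6 | [2-(chloromethyl)prop-2-en-1-yl]trimethylsilane | C=C(CCl)C[Si](C)(C)C | starting material
7 | (5R)-5-(propan-2-yl)-5-[(triethylsilyl)oxy]-2-{3-[(trimethylsilyl)methyl]but-3-en-1-yl}cyclopent-1-ene-1-carbaldehyde (not isolated; reacts on as its O-silyl oxocarbenium ion) | C=C(C[Si](C)(C)C)CCC1=C(C=O)[C@](O[Si](CC)(CC)CC)(C(C)C)CC1 | intermediate
8 | (3R)-6-methylidene-3-(propan-2-yl)-3-[(triethylsilyl)oxy]-4-[(trimethylsilyl)oxy]-1,2,3,4,5,6,7,8-octahydroazulene (C4 epimers; not isolated) | C=C1CC(O[Si](C)(C)C)C2=C(CC1)CC[C@@]2(O[Si](CC)(CC)CC)C(C)C | intermediate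
9 | (3R)-6-methylidene-3-(propan-2-yl)-1,2,3,4,5,6,7,8-octahydroazulene-3,4-diol (C4 epimers) | C=C1CC(O)C2=C(CC1)CC[C@@]2(O)C(C)C | intermediate
10 | (3R)-3-hydroxy-6-methylidene-3-(propan-2-yl)-2,3,5,6,7,8-hexahydroazulen-4(1H)-one | C=C1CC(=O)C2=C(CC1)CC[C@@]2(O)C(C)C | intermediate
11 | (3R)-3-{[(bromomethyl)dimethylsilyl]oxy}-6-methylidene-3-(propan-2-yl)-2,3,5,6,7,8-hexahydroazulen-4(1H)-one | C=C1CC(=O)C2=C(CC1)CC[C@@]2(O[Si](C)(C)CBr)C(C)C | intermediate
12 | trans-fused ketone with an O3–SiMe2–CH2–C8a bridge (oxasilane ring cis to O3; 3a-H on the opposite face) | C=C1CC(=O)[C@@H]2[C@@]3(C[Si](C)(C)O[C@@]2(C(C)C)CC3)CC1 | intermediate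
13 | C4 alcohol of 12 (4-OH cis to 3a-H) | C=C1C[C@H](O)[C@@H]2[C@@]3(C[Si](C)(C)O[C@@]2(C(C)C)CC3)CC1 | intermediate
14 | (3R,3aS,4S,8aS)-8a-methyl-6-methylidene-3-(propan-2-yl)decahydroazulene-3,4-diol | C=C1C[C@H](O)[C@@H]2[C@](C)(CC[C@@]2(O)C(C)C)CC1 | intermediate
15 | 4-acetoxybenzoic acid | CC(=O)Oc1ccc(cc1)C(=O)O | starting material
16 | (3R,3aS,4S,8aS)-3-hydroxy-8a-methyl-6-methylidene-3-(propan-2-yl)decahydroazulen-4-yl 4-(acetyloxy)benzoate | C=C1C[C@H](OC(=O)c2ccc(OC(C)=O)cc2)[C@@H]2[C@](C)(CC[C@@]2(O)C(C)C)CC1 | intermediate
17 | (3R,3aS,4S,7S,8aR)-3,7-dihydroxy-8a-methyl-6-methylidene-3-(propan-2-yl)decahydroazulen-4-yl 4-(acetyloxy)benzoate | C=C1C[C@H](OC(=O)c2ccc(OC(C)=O)cc2)[C@@H]2[C@](C)(CC[C@@]2(O)C(C)C)C[C@@H]1O | intermediate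
18 | ferugin, (3R,3aS,4S,7S,8aR)-3,7-dihydroxy-8a-methyl-6-methylidene-3-(propan-2-yl)decahydroazulen-4-yl 4-hydroxybenzoate | C=C1C[C@H](OC(=O)c2ccc(O)cc2)[C@@H]2[C@](C)(CC[C@@]2(O)C(C)C)C[C@@H]1O | target

**Count and risks**

Total step count: 13. Longest linear sequence: 13 steps (1 to 18; 6 and 15 are bought).

Steps most likely to fail:

1. Step 5 (Proposed new method). After the first C–C bond is formed, the allylsilane may add in the conjugate sense to C8a, or lose its silyl group by protonation, so that the seven-membered ring does not close; the tertiary allylic silyl ether may also ionise under the silyl triflate. Fallback with known chemistry, from 5 to 9: γ-alkylation of 5 with 3-bromo-2-(bromomethyl)prop-1-ene promoted by AgOCOCF3 in CH2Cl2 should give bromo enal F1. Ring closure by intramolecular Nozaki–Hiyama–Kishi allylation with CrCl2 in THF (the allylchromium adds only 1,2 to the aldehyde and transposes to leave the exocyclic methylene) should give silyl ether alcohol F2. Bu4NF then gives 9.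

2. Step 8. The silylmethyl radical may be reduced by the tin hydride before it cyclises, or may close 5-exo onto C3a instead of 6-endo onto C8a. Fallback, from 10 to 14: conjugate addition of Me2CuLi in Et2O at −40 → 0 °C, in which the lithium alkoxide at C3 and the isopropyl group on the other face should send the methyl group cis to the hydroxyl. Protonation of the enolate at C3a from the face opposite the new methyl group should give β-hydroxy ketone F3. Reduction with Li in NH3 as in step 9 then gives 14.

3. Step 12. Poor facial selectivity of the oxygen transfer to C7, or over-oxidation of the new allylic alcohol to the enone. Fallback, from 16 to 17: the oxidation is driven through on purpose (SeO2 in dioxane, then MnO2) to the C7 ketone F4. This is reduced under reagent control with the (R)-Me-CBS oxazaborolidine and catecholborane in toluene at −78 °C, the exocyclic alkenyl carbon acting as the large group, to give 17.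

Further compounds
F1 | step 5 | (5R)-2-[3-(bromomethyl)but-3-en-1-yl]-5-(propan-2-yl)-5-[(triethylsilyl)oxy]cyclopent-1-ene-1-carbaldehyde | C=C(CBr)CCC1=C(C=O)[C@](O[Si](CC)(CC)CC)(C(C)C)CC1
F2 | step 5 | (3R)-6-methylidene-3-(propan-2-yl)-3-[(triethylsilyl)oxy]-1,2,3,4,5,6,7,8-octahydroazulen-4-ol (C4 epimers) | C=C1CC(O)C2=C(CC1)CC[C@@]2(O[Si](CC)(CC)CC)C(C)C
F3 | step 8 | (3R,3aR,8aS)-3-hydroxy-8a-methyl-6-methylidene-3-(propan-2-yl)octahydroazulen-4(1H)-one | C=C1CC(=O)[C@@H]2[C@](C)(CC[C@@]2(O)C(C)C)CC1
F4 | step 12 | (3R,3aS,4S,8aR)-3-hydroxy-8a-methyl-6-methylidene-7-oxo-3-(propan-2-yl)decahydroazulen-4-yl 4-(acetyloxy)benzoate | C=C1C[C@H](OC(=O)c2ccc(OC(C)=O)cc2)[C@@H]2[C@](C)(CC[C@@]2(O)C(C)C)CC1=O
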